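The dihydropyran ring is cut at C3–C4 and O1–C2. Its O1–C8a–C4a–C4 part is read as an o-quinone methide of ring A, stabilised by the C7 oxygen para to C4a, and C2–C3 as the enamine of (2,3,4,5-tetramethoxyphenyl)acetaldehyde, C3 being benzylic to ring B. An aminocatalytic formal oxa-[4+2] then joins the two aryl halves, closes the pyran ring as a chroman-2-ol and sets C3 (S) in one operation. The precursors are a 2-(tosylmethyl)phenol and an arylacetaldehyde, neither of which contains the heterocycle. Ionic hydrogenation of the lactol and hydrogenolysis of the benzyl ether finish the synthesis.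

Key step: step 5

Remark: 2,4-dihydroxy-3-methoxybenzaldehyde (1), 1,2,3,4-tetramethoxybenzene (5) and ethylene oxide (6, as a THF solution) are taken as catalogue chemicals.

Step 1
Reactants: 1 2,4-dihydroxy-3-methoxybenzaldehyde
Product: 2 4-(benzyloxy)-2-hydroxy-3-methoxybenzaldehyde
Conditions: BnBr (1.05 equiv), NaHCO3, KI (cat.), MeCN, 60 °C
Reagents that add atoms: benzyl bromide, BrCc1ccccc1
Why: Williamson ether synthesis: the 2-OH is held in a hydrogen bond to the ortho-formyl group, so the weak base should ionise and benzylate only the more acidic, unchelated 4-OH.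

Step 2
Reactants: 2 4-(benzyloxy)-2-hydroxy-3-methoxybenzaldehyde
Product: 4 3-(benzyloxy)-2-methoxy-6-[(4-methylphenyl)sulfonylmethyl]phenol, via salicyl alcohol 3 (not isolated)
Conditions: NaBH4 (0.5 equiv), THF/EtOH, 0 °C; then TolSO2Na (3 equiv), aq. HCO2H, rt
Reagents that add atoms: sodium p-toluenesulfinate, Cc1ccc(cc1)S(=O)[O-].[Na+]
Why: Borohydride reduction of the aldehyde followed by acid-promoted SN1-type sulfinate substitution: the p-benzyloxy-activated salicyl alcohol 3 ionises in aqueous formic acid and the sulfinate is alkylated at sulfur to give the bench-stable sulfone, the storable precursor of the quinone methide.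

Step 3
Reactants: 5 1,2,3,4-tetramethoxybenzene; 6 ethylene oxide
Product: 8 2-(2,3,4,5-tetramethoxyphenyl)ethan-1-ol, via aryllithium 7 (not isolated)
Conditions: n-BuLi, TMEDA, THF, 0 °C; then 6, −78 °C → rt; H2O
Reagents that add atoms: none
Why: Directed ortho-lithiation (the two ring C–H are equivalent, each ortho to OMe) followed by epoxide ring opening by the aryllithium installs the two-carbon chain that becomes C3 and C2.

Step 4
Reactants: 8 2-(2,3,4,5-tetramethoxyphenyl)ethan-1-ol
Product: 9 (2,3,4,5-tetramethoxyphenyl)acetaldehyde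
Conditions: Dess–Martin periodinane, CH2Cl2, 0 °C → rt
Reagents that add atoms: none
Why: Dess–Martin oxidation stops cleanly at the aldehyde under mild, non-aqueous conditions that should spare the enolisable, electron-rich arylacetaldehyde, which is used at once.

Step 5
Reactants: 4 3-(benzyloxy)-2-methoxy-6-[(4-methylphenyl)sulfonylmethyl]phenol; 9 (2,3,4,5-tetramethoxyphenyl)acetaldehyde (1.5 equiv)
Product: 12 (3S)-7-(benzyloxy)-8-methoxy-3-(2,3,4,5-tetramethoxyphenyl)chroman-2-ol, via o-quinone methide 10 (not isolated), via open-chain hydroxy aldehyde 11 (not isolated)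
Conditions: (S)-α,α-diphenylprolinol trimethylsilyl ether (20 mol %), NaHCO3 (2 equiv), CH2Cl2/H2O (10:1), 0 °C
Reagents that add atoms: none
Why: Bicarbonate deprotonates the phenol of 4 and, pushed by the C7 benzyloxy group para to the benzylic carbon, p-toluenesulfinate leaves to give o-quinone methide 10, a 1-oxadiene built from O1, C8a, C4a and C4; meanwhile 9 and the amine form the conjugated (E)-enamine, whose β-carbon (the future C3) adds to the exocyclic CH2 of 10 with re-aromatisation of ring A. Hydrolysis of the iminium ion gives 11, and its phenol closes onto the aldehyde (6-exo-trig hemiacetalisation, O1–C2), so that the step is a formal inverse-electron-demand oxa-[4+2] cycloaddition in which C3–C4 forms first and O1–C2 second. The closest known reaction type is the diarylprolinol silyl ether-catalysed Michael addition/hemiacetalisation of aldehydes with o-quinone methides released from 2-(sulfonylmethyl)phenols (enamine catalysis). C3 is controlled by the catalyst: the CPh2(OTMS) group of the (S)-amine shields one face of the anti-(E)-enamine and C4 is delivered to the open face, which by the usual model for this catalyst should give (3S); the anomeric C2 forms as a mixture and is removed in step 6. The step needs capture of 10 at carbon by the enamine faster than oligomerisation of 10 or N-alkylation of the catalyst, which the hindered amine, the slow heterogeneous release of 10 and the excess of 9 should secure. It also needs the C3–H (benzylic, α to a masked aldehyde) to stay in place, which is favoured because the product rests as the closed lactol, an α-branched aldehyde re-forms an enamine only slowly, and the base is weak.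

Step 6
Reactants: 12 (3S)-7-(benzyloxy)-8-methoxy-3-(2,3,4,5-tetramethoxyphenyl)chroman-2-ol
Product: 13 (3S)-7-(benzyloxy)-8-methoxy-3-(2,3,4,5-tetramethoxyphenyl)chromane
Conditions: Et3SiH (3 equiv), BF3·OEt2 (1.5 equiv), CH2Cl2, −78 → −30 °C
Reagents that add atoms: none
Why: Ionic hydrogenation of a lactol: BF3 ionises the anomeric OH to the cyclic oxocarbenium ion and Et3SiH delivers hydride to C2, while the low temperature and excess silane should keep reduction faster than loss of the C3 proton, so that C3 is carried through unchanged.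

Step 7
Reactants: 13 (3S)-7-(benzyloxy)-8-methoxy-3-(2,3,4,5-tetramethoxyphenyl)chromane
Product: 14 (3S)-8-methoxy-3-(2,3,4,5-tetramethoxyphenyl)chroman-7-ol
Conditions: H2 (1 atm), 10% Pd/C, EtOAc/MeOH, rt
Reagents that add atoms: none
Why: Catalytic hydrogenolysis cleaves only the benzylic C–O bond of the benzyl aryl ether; the chroman ether, the methyl ethers and the C3–H stereocentre are inert.

Compound list
1 | 2,4-dihydroxy-3-methoxybenzaldehyde | O=Cc1ccc(O)c(OC)c1O | starting material
2 | 4-(benzyloxy)-2-hydroxy-3-methoxybenzaldehyde | O=Cc1ccc(OCc2ccccc2)c(OC)c1O | intermediate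
3 | 3-(benzyloxy)-6-(hydroxymethyl)-2-methoxyphenol (salicyl alcohol, not isolated) | OCc1ccc(OCc2ccccc2)c(OC)c1O | intermediate
4 | 3-(benzyloxy)-2-methoxy-6-[(4-methylphenyl)sulfonylmethyl]phenol | Cc1ccc(cc1)S(=O)(=O)Cc1ccc(OCc2ccccc2)c(OC)c1O | intermediate
5 | 1,2,3,4-tetramethoxybenzene | COc1ccc(OC)c(OC)c1OC | starting material
6 | ethylene oxide | C1CO1 | starting material
7 | (2,3,4,5-tetramethoxyphenyl)lithium (not isolated) | [Li]c1cc(OC)c(OC)c(OC)c1OC | intermediate
8 | 2-(2,3,4,5-tetramethoxyphenyl)ethan-1-ol | OCCc1cc(OC)c(OC)c(OC)c1OC | intermediate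
9 | (2,3,4,5-tetramethoxyphenyl)acetaldehyde | O=CCc1cc(OC)c(OC)c(OC)c1OC | intermediate
10 | 3-(benzyloxy)-2-methoxy-6-methylidenecyclohexa-2,4-dien-1-one (o-quinone methide, not isolated) | C=C1C=CC(OCc2ccccc2)=C(OC)C1=O | intermediate
11 | (2S)-3-[4-(benzyloxy)-2-hydroxy-3-methoxyphenyl]-2-(2,3,4,5-tetramethoxyphenyl)propanal (not isolated) | COc1cc([C@@H](C=O)Cc2ccc(OCc3ccccc3)c(OC)c2O)c(OC)c(OC)c1OC | intermediate
12 | (3S)-7-(benzyloxy)-8-methoxy-3-(2,3,4,5-tetramethoxyphenyl)chroman-2-ol (both C2 anomers) | COc1cc([C@H]2C(O)Oc3c(ccc(OCc4ccccc4)c3OC)C2)c(OC)c(OC)c1OC | intermediate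
13 | (3S)-7-(benzyloxy)-8-methoxy-3-(2,3,4,5-tetramethoxyphenyl)chromane | COc1cc([C@H]2COc3c(ccc(OCc4ccccc4)c3OC)C2)c(OC)c(OC)c1OC | intermediate
14 | (3S)-8-methoxy-3-(2,3,4,5-tetramethoxyphenyl)chroman-7-ol | COc1cc([C@H]2COc3c(ccc(O)c3OC)C2)c(OC)c(OC)c1OC | target

Total step count: 7. Longest linear sequence: 5 (steps 1, 2, 5, 6, 7; steps 3 and 4 form the second branch, which joins at step 5).

Steps most likely to fail

Step 5. N-alkylation of the amine catalyst by 10, or self-condensation of 10, may outrun C–C bond formation. Proton exchange at C3 of the lactol, through the enamine or enolate of its open form, may also erode the enantiomeric purity. The fallback sets out from 4 and 9 and comes back at 13, replacing steps 5 and 6. Aldehyde 9 is condensed with morpholine (MgSO4, toluene) to the enamine 4-[(E)-2-(2,3,4,5-tetramethoxyphenyl)ethenyl]morpholine F1, which is used in excess. Quinone methide 10, released from 4 with Na2CO3 in MeCN, should be taken up by F1 in a thermal inverse-electron-demand hetero-Diels–Alder reaction to give the racemic aminal 4-[7-(benzyloxy)-8-methoxy-3-(2,3,4,5-tetramethoxyphenyl)chroman-2-yl]morpholine F2. TsOH (cat.) in warm toluene should eliminate morpholine to give the achiral enol ether 7-(benzyloxy)-8-methoxy-3-(2,3,4,5-tetramethoxyphenyl)-4H-chromene F3. Iridium–phosphinooxazoline-catalysed asymmetric hydrogenation of F3 (H2, CH2Cl2, catalyst antipode chosen for S) then sets C3 and gives 13, so the configuration no longer rests on an epimerisable intermediate.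

Step 6. Reversible loss of the C3 proton from the oxocarbenium ion (towards the 4H-chromene) would scramble C3, and the cation may alkylate one of the electron-rich rings. The fallback sets out from 12 and comes back at 13. NaBH4 (EtOH, 0 °C) should reduce the open-chain aldehyde tautomer of 12 to the diol (2S)-3-[4-(benzyloxy)-2-hydroxy-3-methoxyphenyl]-2-(2,3,4,5-tetramethoxyphenyl)propan-1-ol F4. An intramolecular Mitsunobu etherification (PPh3, DIAD, THF, 0 °C; phenol as the acid partner, SN2 at the primary carbon) then closes the ring to 13 without a cation next to C3.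

Step 2. Acid-induced self-condensation of the very electron-rich salicyl alcohol, through its protonated quinone methide, may outrun capture by sulfinate. The fallback sets out from 2 and comes back at 10. Reductive amination of 2 with dimethylamine (Me2NH·HCl, NaBH(OAc)3, DCE) should give the Mannich base 3-(benzyloxy)-6-[(dimethylamino)methyl]-2-methoxyphenol F5. MeI (MeCN, rt, no base) quaternises the nitrogen to [4-(benzyloxy)-2-hydroxy-3-methoxyphenyl]methyl-trimethylammonium iodide F6. Under the conditions of step 5, F6 should lose trimethylamine to give 10, which enters the key step in place of the one released from 4.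

Further compounds
F1 | step 5 | 4-[(E)-2-(2,3,4,5-tetramethoxyphenyl)ethenyl]morpholine | COc1cc(/C=C/N2CCOCC2)c(OC)c(OC)c1OC
F2 | step 5 | rac-4-[7-(benzyloxy)-8-methoxy-3-(2,3,4,5-tetramethoxyphenyl)chroman-2-yl]morpholine | COc1cc(C2Cc3ccc(OCc4ccccc4)c(OC)c3OC2N2CCOCC2)c(OC)c(OC)c1OC
F3 | step 5 | 7-(benzyloxy)-8-methoxy-3-(2,3,4,5-tetramethoxyphenyl)-4H-chromene | COc1cc(C2=COc3c(ccc(OCc4ccccc4)c3OC)C2)c(OC)c(OC)c1OC
F4 | step 6 | (2S)-3-[4-(benzyloxy)-2-hydroxy-3-methoxyphenyl]-2-(2,3,4,5-tetramethoxyphenyl)propan-1-ol | COc1cc([C@@H](CO)Cc2ccc(OCc3ccccc3)c(OC)c2O)c(OC)c(OC)c1OC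
F5 | step 2 | 3-(benzyloxy)-6-[(dimethylamino)methyl]-2-methoxyphenol | CN(C)Cc1ccc(OCc2ccccc2)c(OC)c1O
F6 | step 2 | [4-(benzyloxy)-2-hydroxy-3-methoxyphenyl]methyl-trimethylammonium iodide | C[N+](C)(C)Cc1ccc(OCc2ccccc2)c(OC)c1O.[I-]
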